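Assumption: by CIP analysis the stereodescriptor in the SMILES is (R) at C-2, the carbinol carbon. Compounds 1, 4 and 8 are taken as commercial.

## Retrosynthetic overview
1. The chalcone route (Claisen–Schmidt, then asymmetric epoxidation or dihydroxylation, then reductive opening) and enolate α-hydroxylation are deliberately avoided.
2. Bold key step: both C-prenyl groups are removed together. The last step is a two-fold aromatic Claisen rearrangement of a bis(1,1-dimethylallyl) aryl ether on the unprotected ketol.
3. The bis-ether comes from the free tetrol core by a chemoselective double Pd-catalysed O-tert-prenylation. No protecting group is ever removed while a prenyl group is present.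
4. The core is cut at the aryl–acyl bond: 2,4-bis(benzyloxy)phenyllithium plus the Weinreb amide of an (R)-aryl-lactic acid. The stereocentre is bought as D-tyrosine and kept by diazotisation with retention.
5. No rings are formed. Both benzene rings are purchased.

## Route

**Step 1**
Reactants: 1, O-benzyl-D-tyrosine, (R)
Product: 2, (2R)-3-[4-(benzyloxy)phenyl]-2-hydroxypropanoic acid
Conditions: NaNO2 (3 equiv), 1 M aq H2SO4/1,4-dioxane, 0 °C to rt, 16 h
Reagents that add atoms: water, O
Why: Deaminative hydroxylation by diazotisation runs through the α-lactone formed by carboxylate participation (double inversion), so the (R) centre is kept with net retention, and the benzyl cap prevents nitrosation of the phenol ring.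

**Step 2**
Reactants: 2
Product: 3, (2R)-3-[4-(benzyloxy)phenyl]-2-hydroxy-N-methoxy-N-methylpropanamide
Conditions: MeNHOMe·HCl, EDC·HCl, HOBt, N-methylmorpholine, CH2Cl2, 0 °C to rt
Reagents that add atoms: N,O-dimethylhydroxylamine hydrochloride, CNOC.Cl
Why: In this carbodiimide/HOBt Weinreb amide synthesis the amine outcompetes the secondary OH for the active ester, and an α-hydroxy acid has no oxazolone pathway, so C-2 stays (R).

**Step 3**
Reactants: 4, 4-bromoresorcinol
Product: 5, 2,4-bis(benzyloxy)-1-bromobenzene
Conditions: BnBr (2.3 equiv), K2CO3, DMF, rt to 50 °C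
Reagents that add atoms: benzyl bromide, BrCc1ccccc1
Why: Williamson etherification alkylates both phenols and leaves the aryl bromide untouched.

**Step 4**
Reactants: 5 (2.5 equiv) and 3
Product: 6, (2R)-1-[2,4-bis(benzyloxy)phenyl]-3-[4-(benzyloxy)phenyl]-2-hydroxypropan-1-one
Conditions: 5, n-BuLi (2.4 equiv), THF, −78 °C, 30 min; add 3 in THF, −78 to −30 °C; cold quench with AcOH/THF, then aq NH4Cl
Reagents that add atoms: none beyond reactants 3 and 5
Why: In this Br/Li exchange and Weinreb ketone synthesis the first equivalent of ArLi forms the α-alkoxide, which together with the N-methoxy-chelated tetrahedral intermediate blocks over-addition and α-deprotonation, so the ketone is released only on the cold quench with C-2 still (R).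

**Step 5**
Reactants: 6
Product: 7, (2R)-1-(2,4-dihydroxyphenyl)-2-hydroxy-3-(4-hydroxyphenyl)propan-1-one
Conditions: H2 (1 atm), 10% Pd/C, EtOAc/EtOH, rt, monitored
Reagents that add atoms: none
Why: Catalytic hydrogenolysis cleaves the three O-benzyl bonds, while the donor-substituted aryl ketone and the non-benzylic carbinol are not reduced at 1 atm and the neutral medium leaves the stereocentre alone.

**Step 6**
Reactants: 8, 2-methylbut-3-en-2-ol
Product: 9, tert-butyl (2-methylbut-3-en-2-yl) carbonate
Conditions: n-BuLi, THF, 0 °C; Boc2O, 0 °C to rt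
Reagents that add atoms: di-tert-butyl dicarbonate, CC(C)(C)OC(=O)OC(=O)OC(C)(C)C
Why: Acylation of the lithium alkoxide with Boc2O gives the mixed tertiary allylic carbonate, which ionises readily on Pd(0).

**Step 7**
Reactants: 7 and 9 (2.3 equiv)
Product: 10, (2R)-2-hydroxy-1-{2-hydroxy-4-[(2-methylbut-3-en-2-yl)oxy]phenyl}-3-{4-[(2-methylbut-3-en-2-yl)oxy]phenyl}propan-1-one
Conditions: Pd(PPh3)4 (5–10 mol %), THF, 0–5 °C, stopped as soon as 7 and the mono-ethers are consumed
Reagents that add atoms: 9, CC(C)(C)OC(=O)OC(C)(C)C=C (delivers two C5H9 units; CO2 and t-BuOH are lost)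
Why: In this decarboxylative Tsuji–Trost O-allylation ("reverse prenylation") phenoxides attack the more substituted π-allyl terminus under kinetic control to give tertiary ethers, only the two unchelated phenols react because the ketone-chelated, hindered 2-OH and the aliphatic OH are poor nucleophiles, and the phenol-buffered medium at 0 °C (no added base) does not enolise the ketol.

**Step 8 (key step)**
Reactants: 10
Product: 11, glycybridin C, (2R)-1-[2,4-dihydroxy-3-(3-methylbut-2-en-1-yl)phenyl]-2-hydroxy-3-[4-hydroxy-3-(3-methylbut-2-en-1-yl)phenyl]propan-1-one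
Conditions: degassed toluene (0.02 M), cat. BHT, sealed tube, 115 °C, 6–10 h
Reagents that add atoms: none
Why: In this two-fold aromatic Claisen [3,3] rearrangement each ether delivers its CH2 terminus to an ortho carbon and gives a linear prenyl group after tautomerisation; ring B has two equivalent ortho sites, ring A migrates to C-3 because the chelated 2-OH/C=O raises C3–C4 double-bond character (the bias that turns 4-allyloxy-2-hydroxyacetophenone into its 3-allyl isomer), and the gem-dimethyl acceleration allows a neutral, aprotic 115 °C that leaves the (R) centre untouched.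

## Compound list
| No. | Name | SMILES | Role |
|---|---|---|---|
| 1 | O-benzyl-D-tyrosine | N[C@H](Cc1ccc(OCc2ccccc2)cc1)C(=O)O | starting material |
| 2 | (2R)-3-[4-(benzyloxy)phenyl]-2-hydroxypropanoic acid | O[C@H](Cc1ccc(OCc2ccccc2)cc1)C(=O)O | intermediate |
| 3 | (2R)-Weinreb amide of 2 | O[C@H](Cc1ccc(OCc2ccccc2)cc1)C(=O)N(C)OC | intermediate |
| 4 | 4-bromoresorcinol | Oc1ccc(Br)c(O)c1 | starting material |
| 5 | 2,4-bis(benzyloxy)-1-bromobenzene | Brc1ccc(OCc2ccccc2)cc1OCc1ccccc1 | intermediate |
| 6 | (2R)-tribenzyl α-hydroxy ketone | O[C@H](Cc1ccc(OCc2ccccc2)cc1)C(=O)c1ccc(OCc2ccccc2)cc1OCc1ccccc1 | intermediate |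
| 7 | (2R)-1-(2,4-dihydroxyphenyl)-2-hydroxy-3-(4-hydroxyphenyl)propan-1-one | O[C@H](Cc1ccc(O)cc1)C(=O)c1ccc(O)cc1O | intermediate |
| 8 | 2-methylbut-3-en-2-ol | CC(C)(O)C=C | starting material |
| 9 | tert-butyl (2-methylbut-3-en-2-yl) carbonate | CC(C)(C)OC(=O)OC(C)(C)C=C | intermediate |
| 10 | (2R)-bis(1,1-dimethylallyl) ether | O[C@H](Cc1ccc(OC(C)(C)C=C)cc1)C(=O)c1ccc(OC(C)(C)C=C)cc1O | intermediate |
| 11 | glycybridin C, (R) | CC(C)=CCc1cc(C[C@@H](O)C(=O)c2ccc(O)c(CC=C(C)C)c2O)ccc1O | target |

## Summary
Total step count: 8.
Longest linear sequence: 6 (steps 1, 2, 4, 5, 7, 8).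

Steps most likely to fail:
1. **Step 8.** The risks are the ring-A C-5 regioisomer, loss of isoprene, and thermal erosion of ee.
   - Fallback: drop the pericyclic transfer. Bis-iodinate core 7 with I2/HIO3, at ring A C-3 between the two OH groups and on ring B ortho to OH.
   - Then run a two-fold Pd-catalysed Stille prenylation with tributyl(prenyl)stannane.
2. **Step 7.** The risks are alkylation of the 2-OH and Pd-mediated isomerisation to linear O-prenyl ethers, mainly on the acidic ring-A phenol.
   - Fallback: build the tertiary ethers without π-allyl chemistry.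
   - Use Cu-catalysed 1,1-dimethylpropargylation of the two free phenols with a 2-methylbut-3-yn-2-yl carbonate, then Lindlar semi-hydrogenation to 10.
3. **Step 4.** The risks are sluggish addition to the alkoxide-bearing amide, benzylic metalation, and epimerisation on work-up.
   - Fallback: replace carbanion chemistry with a neutral Liebeskind–Srogl coupling.
   - The partners are the O-TBS S-aryl thioester of 2 and 2,4-bis(benzyloxy)phenylboronic acid with Pd(0)/CuTC; fluoride desilylation then rejoins the route at 6.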